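**Retrosynthetic overview**

1. Target: ring A (ten-membered carbocycle C1–C10, both ring alkenes C1=C10 and C4=C5 cis) fused at C6–C7 to ring B (α-methylene-γ-lactone O–C12(=O)–C11(=C13)–C7–C6). C8 and C9 carry the angelates, C14 is the CHO on C10, C15 the CH2OH on C4 (germacrane locants). Last operations: double angeloylation of an 8,9-diol, PMB removal and oxidation at C14, desilylation at O15.
2. Key disconnection C7–C8 (opens ring A): the precursor is 3-(bromomethyl)butenolide 19, whose side chain ends in a C8 aldehyde with a free 9-OH. Enabling feature: C13–C11=C7 is an allyl unit inside ring B. A metal at C13 (from C13–Br) turns C7, normally the electrophilic β-carbon of the unsaturated lactone, into a nucleophile for the C8 carbonyl (two acceptor carbons joined by reductive polarity reversal). The allyl shift returns the C11=C13 exo-methylene, and the 9-OH next to C8 offers chelation.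
3. Ring B is formed first (2-(bromomethyl)acrylate of the C6 carbinol, then ring-closing metathesis C7=C11). Ring A is closed second by the indium-mediated allylation, which also sets C7 and C8.
4. C3–C4: B-alkyl Suzuki–Miyaura union of a (Z)-vinyl iodide (C4–C7 and C15; C6 from a catalytic asymmetric alkynylation, alkene geometry from hydroalumination–iodination) with the 9-BBN adduct of a diene (C1–C3, C8–C10, C14).
5. The diene comes from chiral-pool ester 1 (C8, C9 with its stereocentre, C10, C14) and acrolein (C1–C3) by aldol addition and E1cB elimination.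

Key step: step 12

Assumption: (R,R)-ProPhenol is taken to deliver the alkynylzinc to the Re face of (E)-but-2-enal, giving (S)-10; if the sense proves opposite, the (S,S)-ligand is used.

**Route**

Step 1
Reactants: 1 methyl (S)-2-(2,2-dimethyl-1,3-dioxolan-4-yl)acetate; 2 acrolein
Product: 3 methyl 2-[(4S)-2,2-dimethyl-1,3-dioxolan-4-yl]-3-hydroxypent-4-enoate (diastereomer mixture at C2 and C3)
Conditions: LiN(iPr)2 (LDA), THF, −78 °C; then 2, −78 °C; aq. NH4Cl
Reagents that add atoms: none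
Why: The kinetic lithium ester enolate, which should not expel the dioxolane oxygen at −78 °C, undergoes 1,2-aldol addition to the enal; the two new stereocentres are left uncontrolled because step 2 destroys both, and C9 from the chiral pool is untouched.

Step 2
Reactants: 3 methyl 2-[(4S)-2,2-dimethyl-1,3-dioxolan-4-yl]-3-hydroxypent-4-enoate
Product: 5 methyl (2E)-2-[(4S)-2,2-dimethyl-1,3-dioxolan-4-yl]penta-2,4-dienoate, via allylic acetate 4 (not isolated)
Conditions: Ac2O, Et3N, DMAP (cat.), CH2Cl2, 0 °C; then DBU, rt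
Reagents that add atoms: none
Why: Acetylation followed by DBU-induced E1cB elimination should give the conjugated dienoate as the (2E) isomer (vinyl anti to the ester, the expected thermodynamic and kinetic product); the acetate is a far better leaving group than the acetal oxygen, so the C9 dioxolane survives.

Step 3
Reactants: 5 methyl (2E)-2-[(4S)-2,2-dimethyl-1,3-dioxolan-4-yl]penta-2,4-dienoate
Product: 6 (2Z)-2-[(4S)-2,2-dimethyl-1,3-dioxolan-4-yl]penta-2,4-dien-1-ol
Conditions: iBu2AlH (DIBAL-H), CH2Cl2, −78 °C; aq. KNaC4H4O6 (potassium sodium tartrate) work-up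
Reagents that add atoms: none
Why: DIBAL-H reduction of the conjugated ester proceeds 1,2 to the allylic alcohol without touching the acetonide or the diene; the alkene geometry is unchanged and only the CIP descriptor switches.

Step 4
Reactants: 6 (2Z)-2-[(4S)-2,2-dimethyl-1,3-dioxolan-4-yl]penta-2,4-dien-1-ol
Product: 7 (4S)-4-[(1Z)-1-{[(4-methoxyphenyl)methoxy]methyl}buta-1,3-dien-1-yl]-2,2-dimethyl-1,3-dioxolane
Conditions: NaH, 4-methoxybenzyl chloride, Bu4NI (cat.), THF/DMF, 0 °C to rt
Reagents that add atoms: 4-methoxybenzyl chloride, COc1ccc(CCl)cc1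
Why: Williamson etherification of the primary allylic alkoxide installs the PMB group that later allows C14 to be unmasked independently of O15.

Step 5
Reactants: 8 tert-butyl(diphenyl)(prop-2-yn-1-yloxy)silane; 9 (E)-but-2-enal
Product: 10 (4S,5E)-1-{[tert-butyl(diphenyl)silyl]oxy}hept-5-en-2-yn-4-ol
Conditions: (R,R)-ProPhenol [2,6-bis{[(R)-2-(hydroxydiphenylmethyl)pyrrolidin-1-yl]methyl}-4-methylphenol] (10 mol %), Me2Zn, Ph3P=O (20 mol %), toluene, 0 °C; then 9, 0–4 °C
Reagents that add atoms: none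
Why: Catalytic enantioselective alkynylation of an enal by an alkynylzinc under a dinuclear zinc–ProPhenol catalyst sets C6 through face-selective delivery of the alkyne; the propenyl group is a vinyl equivalent that is shed in step 9.

Step 6
Reactants: 10 (4S,5E)-1-{[tert-butyl(diphenyl)silyl]oxy}hept-5-en-2-yn-4-ol
Product: 12 (2Z,4S,5E)-1-{[tert-butyl(diphenyl)silyl]oxy}-2-iodohepta-2,5-dien-4-ol, via cyclic vinylaluminate 11 (not isolated)
Conditions: NaAlH2(OCH2CH2OMe)2 (Red-Al), THF, 0 °C; then I2, THF, −78 °C to 0 °C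
Reagents that add atoms: iodine, II
Why: Hydroxyl-directed trans-hydroalumination of the propargylic alcohol places aluminium on the distal alkyne carbon (C4) in a five-membered oxa-aluminacycle, and iodinolysis with retention gives the vinyl iodide with iodine cis to C6.

Step 7
Reactants: 7 (4S)-4-[(1Z)-1-{[(4-methoxyphenyl)methoxy]methyl}buta-1,3-dien-1-yl]-2,2-dimethyl-1,3-dioxolane; 12 (2Z,4S,5E)-1-{[tert-butyl(diphenyl)silyl]oxy}-2-iodohepta-2,5-dien-4-ol
Product: 14 (2E,4S,5E,9Z)-6-{[tert-butyl(diphenyl)silyl]oxymethyl}-10-[(4S)-2,2-dimethyl-1,3-dioxolan-4-yl]-11-[(4-methoxyphenyl)methoxy]undeca-2,5,9-trien-4-ol, via B-alkyl-9-BBN borane 13 (not isolated)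
Conditions: 7 (1.3 equiv), 9-BBN dimer, THF, 0 °C to rt; then 12, Pd(dppf)Cl2 (5 mol %), AsPh3, Cs2CO3, DMF/H2O, rt
Reagents that add atoms: none
Why: 9-BBN should add anti-Markovnikov to the monosubstituted terminal alkene of the diene (the trisubstituted alkene is much slower), and the primary alkylborane couples with the vinyl iodide in a B-alkyl Suzuki–Miyaura reaction with retention of geometry, so C3 ends up cis to C6.

Step 8
Reactants: 14 (2E,4S,5E,9Z)-6-{[tert-butyl(diphenyl)silyl]oxymethyl}-10-[(4S)-2,2-dimethyl-1,3-dioxolan-4-yl]-11-[(4-methoxyphenyl)methoxy]undeca-2,5,9-trien-4-ol; 15 2-(bromomethyl)prop-2-enoic acid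
Product: 16 (2E,4S,5E,9Z)-6-{[tert-butyl(diphenyl)silyl]oxymethyl}-10-[(4S)-2,2-dimethyl-1,3-dioxolan-4-yl]-11-[(4-methoxyphenyl)methoxy]undeca-2,5,9-trien-4-yl 2-(bromomethyl)prop-2-enoate
Conditions: 15, N,N'-diisopropylcarbodiimide, DMAP (5 mol %), CH2Cl2, −10 °C to 0 °C
Reagents that add atoms: none
Why: Steglich esterification of the only free hydroxyl (C6–OH) installs C11–C13 with the allylic bromide already in place; low temperature and low DMAP loading limit attack on the bromide.

Step 9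
Reactants: 16 the 2-(bromomethyl)acrylate of 14
Product: 17 (5R)-3-(bromomethyl)-5-[(1E,5Z)-2-{[tert-butyl(diphenyl)silyl]oxymethyl}-6-[(4S)-2,2-dimethyl-1,3-dioxolan-4-yl]-7-[(4-methoxyphenyl)methoxy]hepta-1,5-dien-1-yl]furan-2(5H)-one
Conditions: second-generation Grubbs catalyst RuCl2(=CHPh)(PCy3)(H2IMes) (10 mol %), CH2Cl2 (5 mM), 40 °C
Reagents that add atoms: none
Why: Ring-closing metathesis between the propenyl group on C6 and the 1,1-disubstituted acrylate alkene closes the five-membered butenolide (ring B) with loss of propene; the hindered trisubstituted alkenes should not compete with five-ring closure.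

Step 10
Reactants: 17 the bromomethyl butenolide acetonide
Product: 18 (5R)-3-(bromomethyl)-5-[(1E,5Z,7S)-2-{[tert-butyl(diphenyl)silyl]oxymethyl}-7,8-dihydroxy-6-{[(4-methoxyphenyl)methoxy]methyl}octa-1,5-dien-1-yl]furan-2(5H)-one
Conditions: AcOH/H2O/THF 3:1:1, 40 °C
Reagents that add atoms: none
Why: Acid-catalysed hydrolysis of the terminal isopropylidene acetal should leave the TBDPS ether, the PMB ether and the allylic bromide intact.

Step 11
Reactants: 18 the 8,9-diol
Product: 19 (2S,3Z,7E)-8-[(2R)-4-(bromomethyl)-5-oxo-2,5-dihydrofuran-2-yl]-7-{[tert-butyl(diphenyl)silyl]oxymethyl}-2-hydroxy-3-{[(4-methoxyphenyl)methoxy]methyl}octa-3,7-dienal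
Conditions: TEMPO (20 mol %), PhI(OAc)2 (1.1 equiv), CH2Cl2, 0 °C to rt; crude 19 used at once
Reagents that add atoms: none
Why: Oxoammonium (TEMPO) oxidation is selective for the primary over the secondary hydroxyl of the 1,2-diol and should stop at the aldehyde in anhydrous medium, leaving the 9-OH free for chelation.

Step 12
Reactants: 19 the α-hydroxy aldehyde with the 3-(bromomethyl)butenolide
Product: 21 8β,9α-dihydroxy-14-[(4-methoxyphenyl)methoxy]-15-{[tert-butyl(diphenyl)silyl]oxy}-cis,cis-germacra-1(10),4,11(13)-trien-6α,12-olide (7α-H; 6R,7R,8S,9S), via allylindium dibromide 20 (not isolated)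
Conditions: In powder (4 equiv), THF/H2O 4:1, 2 mM, 25 °C, sonication
Reagents that add atoms: none
Why: Indium inserts into the allylic C13–Br bond to give allylindium 20, which adds through its γ-carbon C7 to the C8 aldehyde in a six-membered cyclic (Zimmerman–Traxler-type) SE2′ transition state, so the C11=C7 double bond moves to C11=C13 and the α-methylene lactone appears as the ring closes; the closest known reaction type is the Barbier/Nozaki–Hiyama–Kishi allylation of aldehydes with 3-(bromomethyl)furan-2(5H)-ones and 2-(bromomethyl)acrylates, including intramolecular ring closures. Ring A is closed by 10-exo-trig attack of C7 on the aldehyde carbon, helped by the two cis trisubstituted alkenes and the butenolide, which fold the C1–C6 tether into a turn. C7 is controlled by C6: the tether leaves C6 on one face of the butenolide and the aldehyde should reach C7 on the other (the H6 side), giving the trans-6,7 fusion, since the cis-fused alternative would force the C5–C6–C7–C8 torsion towards 0° in a ten-membered ring with two cis alkenes. C8 is controlled by C9: the free 9-hydroxyl and the aldehyde oxygen bind the same trivalent indium centre (Cram-chelate), which places the C9–C10 chain axial in the chair and exposes the aldehyde face that leads to the 8,9-threo diol (8β-OH, 9α-OH) and to the syn relation between O8 and C6 across the new bond. The step needs γ- over α-attack of the allyl unit (secured by the cyclic SE2′ pathway, α-attack would also give a twelve-membered ring), ring closure over oligomerisation and protodemetalation (high dilution, water-tolerant allylindium), and attack on the aldehyde only (allylindium reagents do not add to lactones).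

Step 13
Reactants: 21 the macrocyclic 8,9-diol; 22 angelic acid [(Z)-2-methylbut-2-enoic acid]
Product: 23 8β,9α-bis(angeloyloxy)-14-[(4-methoxyphenyl)methoxy]-15-{[tert-butyl(diphenyl)silyl]oxy}-cis,cis-germacra-1(10),4,11(13)-trien-6α,12-olide (6R,7S,8S,9S)
Conditions: 22 (6 equiv), 2,4,6-trichlorobenzoyl chloride, Et3N, toluene, rt; then 21, toluene, 80 °C
Reagents that add atoms: none
Why: Yamaguchi-type acylation of both secondary hydroxyls with the preformed mixed anhydride, run without a nucleophilic catalyst, should preserve the (Z)-geometry of the angelate and avoid conjugate addition to the α-methylene lactone.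

Step 14
Reactants: 23 the bis-angelate PMB ether
Product: 24 8β,9α-bis(angeloyloxy)-14-hydroxy-15-{[tert-butyl(diphenyl)silyl]oxy}-cis,cis-germacra-1(10),4,11(13)-trien-6α,12-olide
Conditions: DDQ, CH2Cl2/aq. NaH2PO4–Na2HPO4 buffer (pH 7) 10:1, 0 °C to rt
Reagents that add atoms: none
Why: Oxidative PMB ether cleavage by DDQ proceeds through the benzylic oxocarbenium ion; the silyl ether, the angelates and the α-methylene lactone are inert to it.

Step 15
Reactants: 24 the C14 allylic alcohol
Product: 25 8β,9α-bis(angeloyloxy)-14-oxo-15-{[tert-butyl(diphenyl)silyl]oxy}-cis,cis-germacra-1(10),4,11(13)-trien-6α,12-olide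
Conditions: TEMPO (20 mol %), PhI(OAc)2 (1.2 equiv), CH2Cl2, rt
Reagents that add atoms: none
Why: TEMPO/PhI(OAc)2 oxidation converts the primary allylic alcohol into the enal under neutral, non-nucleophilic conditions, so the allylic angelate at C9 next to the new enal is not displaced.

Step 16
Reactants: 25 the C14 enal TBDPS ether
Product: 26 8β,9α-bis(angeloyloxy)-15-hydroxy-14-oxo-cis,cis-germacra-1(10),4,11(13)-trien-6α,12-olide (6R,7S,8S,9S), the target
Conditions: HF·pyridine, pyridine, THF, 0 °C to rt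
Reagents that add atoms: none
Why: Buffered fluoride desilylation removes the primary TBDPS ether under mildly acidic conditions that the enal, the angelates and the α-methylene lactone should tolerate.

**Compound list**

1 | methyl (S)-2-(2,2-dimethyl-1,3-dioxolan-4-yl)acetate | COC(=O)C[C@H]1COC(C)(C)O1 | starting material
2 | acrolein (prop-2-enal) | C=CC=O | starting material
3 | methyl 2-[(4S)-2,2-dimethyl-1,3-dioxolan-4-yl]-3-hydroxypent-4-enoate (diastereomer mixture at C2, C3) | COC(=O)C(C(O)C=C)[C@H]1COC(C)(C)O1 | intermediate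
4 | methyl 3-acetoxy-2-[(4S)-2,2-dimethyl-1,3-dioxolan-4-yl]pent-4-enoate (not isolated) | COC(=O)C(C(OC(C)=O)C=C)[C@H]1COC(C)(C)O1 | intermediate
5 | methyl (2E)-2-[(4S)-2,2-dimethyl-1,3-dioxolan-4-yl]penta-2,4-dienoate | COC(=O)/C(=C/C=C)[C@H]1COC(C)(C)O1 | intermediate
6 | (2Z)-2-[(4S)-2,2-dimethyl-1,3-dioxolan-4-yl]penta-2,4-dien-1-ol | OC/C(=C/C=C)[C@H]1COC(C)(C)O1 | intermediate
7 | (4S)-4-[(1Z)-1-{[(4-methoxyphenyl)methoxy]methyl}buta-1,3-dien-1-yl]-2,2-dimethyl-1,3-dioxolane | COc1ccc(COC/C(=C/C=C)[C@H]2COC(C)(C)O2)cc1 | intermediate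
8 | tert-butyl(diphenyl)(prop-2-yn-1-yloxy)silane | C#CCO[Si](c1ccccc1)(c1ccccc1)C(C)(C)C | starting material
9 | (E)-but-2-enal (crotonaldehyde) | C/C=C/C=O | starting material
10 | (4S,5E)-1-{[tert-butyl(diphenyl)silyl]oxy}hept-5-en-2-yn-4-ol | C/C=C/[C@H](O)C#CCO[Si](c1ccccc1)(c1ccccc1)C(C)(C)C | intermediate
11 | sodium cyclic vinylaluminate of 10 (2,5-dihydro-1,2-oxaluminole ate complex, Al on O and on the distal alkyne carbon, two 2-methoxyethoxy ligands; not isolated) | C/C=C/[C@H]1C=C(CO[Si](c2ccccc2)(c2ccccc2)C(C)(C)C)[Al-](OCCOC)(OCCOC)O1.[Na+] | intermediate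
12 | (2Z,4S,5E)-1-{[tert-butyl(diphenyl)silyl]oxy}-2-iodohepta-2,5-dien-4-ol | C/C=C/[C@H](O)/C=C(\I)CO[Si](c1ccccc1)(c1ccccc1)C(C)(C)C | intermediate
13 | 9-{(3Z)-4-[(4S)-2,2-dimethyl-1,3-dioxolan-4-yl]-5-[(4-methoxyphenyl)methoxy]pent-3-en-1-yl}-9-borabicyclo[3.3.1]nonane (not isolated) | COc1ccc(COC/C(=C/CCB2C3CCCC2CCC3)[C@H]2COC(C)(C)O2)cc1 | intermediate
14 | (2E,4S,5E,9Z)-6-{[tert-butyl(diphenyl)silyl]oxymethyl}-10-[(4S)-2,2-dimethyl-1,3-dioxolan-4-yl]-11-[(4-methoxyphenyl)methoxy]undeca-2,5,9-trien-4-ol | C/C=C/[C@H](O)/C=C(\CC/C=C(/COCc1ccc(OC)cc1)[C@H]1COC(C)(C)O1)CO[Si](c1ccccc1)(c1ccccc1)C(C)(C)C | intermediate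
15 | 2-(bromomethyl)prop-2-enoic acid | C=C(CBr)C(=O)O | starting material
16 | 2-(bromomethyl)prop-2-enoate of 14 (ester at the C4 carbinol, S) | C/C=C/[C@H](OC(=O)C(=C)CBr)/C=C(\CC/C=C(/COCc1ccc(OC)cc1)[C@H]1COC(C)(C)O1)CO[Si](c1ccccc1)(c1ccccc1)C(C)(C)C | intermediate
17 | (5R)-3-(bromomethyl)-5-[(1E,5Z)-2-{[tert-butyl(diphenyl)silyl]oxymethyl}-6-[(4S)-2,2-dimethyl-1,3-dioxolan-4-yl]-7-[(4-methoxyphenyl)methoxy]hepta-1,5-dien-1-yl]furan-2(5H)-one | O=C1O[C@H](/C=C(\CC/C=C(/COCc2ccc(OC)cc2)[C@H]2COC(C)(C)O2)CO[Si](c2ccccc2)(c2ccccc2)C(C)(C)C)C=C1CBr | intermediate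
18 | (5R)-3-(bromomethyl)-5-[(1E,5Z,7S)-2-{[tert-butyl(diphenyl)silyl]oxymethyl}-7,8-dihydroxy-6-{[(4-methoxyphenyl)methoxy]methyl}octa-1,5-dien-1-yl]furan-2(5H)-one | O=C1O[C@H](/C=C(\CC/C=C(/COCc2ccc(OC)cc2)[C@H](O)CO)CO[Si](c2ccccc2)(c2ccccc2)C(C)(C)C)C=C1CBr | intermediate
19 | (2S,3Z,7E)-8-[(2R)-4-(bromomethyl)-5-oxo-2,5-dihydrofuran-2-yl]-7-{[tert-butyl(diphenyl)silyl]oxymethyl}-2-hydroxy-3-{[(4-methoxyphenyl)methoxy]methyl}octa-3,7-dienal | O=C1O[C@H](/C=C(\CC/C=C(/COCc2ccc(OC)cc2)[C@H](O)C=O)CO[Si](c2ccccc2)(c2ccccc2)C(C)(C)C)C=C1CBr | intermediate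
20 | allylindium dibromide from 19 (C13–InBr2; not isolated) | O=C1O[C@H](/C=C(\CC/C=C(/COCc2ccc(OC)cc2)[C@H](O)C=O)CO[Si](c2ccccc2)(c2ccccc2)C(C)(C)C)C=C1C[In](Br)Br | intermediate
21 | 8β,9α-dihydroxy-14-[(4-methoxyphenyl)methoxy]-15-{[tert-butyl(diphenyl)silyl]oxy}-cis,cis-germacra-1(10),4,11(13)-trien-6α,12-olide (7α-H; 6R,7R,8S,9S) | C=C1C(=O)O[C@@H]2/C=C(/CO[Si](c3ccccc3)(c3ccccc3)C(C)(C)C)CC/C=C(/COCc3ccc(OC)cc3)[C@H](O)[C@@H](O)[C@@H]12 | intermediate
22 | angelic acid, (Z)-2-methylbut-2-enoic acid | C/C=C(/C)C(=O)O | starting material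
23 | 8β,9α-bis(angeloyloxy)-14-[(4-methoxyphenyl)methoxy]-15-{[tert-butyl(diphenyl)silyl]oxy}-cis,cis-germacra-1(10),4,11(13)-trien-6α,12-olide | C=C1C(=O)O[C@@H]2/C=C(/CO[Si](c3ccccc3)(c3ccccc3)C(C)(C)C)CC/C=C(/COCc3ccc(OC)cc3)[C@H](OC(=O)/C(C)=C\C)[C@@H](OC(=O)/C(C)=C\C)[C@@H]12 | intermediate
24 | 8β,9α-bis(angeloyloxy)-14-hydroxy-15-{[tert-butyl(diphenyl)silyl]oxy}-cis,cis-germacra-1(10),4,11(13)-trien-6α,12-olide | C=C1C(=O)O[C@@H]2/C=C(/CO[Si](c3ccccc3)(c3ccccc3)C(C)(C)C)CC/C=C(/CO)[C@H](OC(=O)/C(C)=C\C)[C@@H](OC(=O)/C(C)=C\C)[C@@H]12 | intermediate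
25 | 8β,9α-bis(angeloyloxy)-14-oxo-15-{[tert-butyl(diphenyl)silyl]oxy}-cis,cis-germacra-1(10),4,11(13)-trien-6α,12-olide | C=C1C(=O)O[C@@H]2/C=C(/CO[Si](c3ccccc3)(c3ccccc3)C(C)(C)C)CC/C=C(/C=O)[C@H](OC(=O)/C(C)=C\C)[C@@H](OC(=O)/C(C)=C\C)[C@@H]12 | intermediate
26 | 8β,9α-bis(angeloyloxy)-15-hydroxy-14-oxo-cis,cis-germacra-1(10),4,11(13)-trien-6α,12-olide (6R,7S,8S,9S) | C=C1C(=O)O[C@@H]2/C=C(/CO)CC/C=C(/C=O)[C@H](OC(=O)/C(C)=C\C)[C@@H](OC(=O)/C(C)=C\C)[C@@H]12 | target

**Step count**

Total: 16 steps. Longest linear sequence: 14 steps (steps 1–4, then 7–16); the branch through steps 5–6 is 12 steps long.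

**Steps most likely to fail, with fallbacks**

Step 12 (key step). What may go wrong: chelation control at the aldehyde is eroded, so C7 adds to the wrong face of C8, and material is lost to protodemetalation or oligomerisation. The fallback gives up chelation and corrects C8 afterwards; it sets out from 19 and comes back at 23. Aldehyde 19 is silylated at O9 (Et3SiCl, imidazole, CH2Cl2, 0 °C) to the 9-O-triethylsilyl aldehyde F1. Ring closure with CrCl2 in THF at high dilution is a Nozaki–Hiyama–Kishi allylation through a non-chelated chair with the C9 chain equatorial (Felkin–Anh); it should give the 8-epi macrocycle F2 (8α-OH, 9α-OSiEt3, trans-lactone). Mitsunobu esterification of F2 with angelic acid 22 (PPh3, DIAD, toluene) inverts C8 to the 8β-angelate F3. HF·pyridine/pyridine at 0 °C removes the triethylsilyl group selectively to the 9α-alcohol F4, and acylation of F4 under the conditions of step 13 gives 23.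

Step 11. What may go wrong: glycol cleavage or over-oxidation of the 1,2-diol by the hypervalent iodine co-oxidant, and ketol isomerisation of the α-hydroxy aldehyde on prolonged exposure. The fallback keeps the diol away from the oxidant; it sets out from 18 and comes back at 19. Diol 18 is persilylated (Me3SiCl, imidazole, CH2Cl2) to the bis(trimethylsilyl) ether F5. Its primary silyl ether is oxidised directly under Swern conditions ((COCl)2, DMSO, −78 °C; Et3N, −78 to −40 °C) to the α-trimethylsilyloxy aldehyde F6. Brief treatment with aqueous citric acid in THF at 0 °C unmasks 19 just before the cyclisation.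

Step 13. What may go wrong: incomplete second acylation of the hindered 8,9-diol, and Z to E isomerisation of the angelate to the tiglate under forcing conditions. The fallback builds the Z-alkene on the ester; it sets out from 21 and comes back at 23. Diol 21 is acylated twice with 2-[bis(2-methylphenoxy)phosphoryl]propanoic acid (N,N'-diisopropylcarbodiimide, DMAP cat., CH2Cl2) to the bis-phosphonate F7. A Z-selective Horner–Wadsworth–Emmons reaction of F7 with acetaldehyde (NaI, DBU, THF, −78 to 0 °C) then forms both angelates and gives 23.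

**Further compounds**

F1 | step 12 | 9-O-triethylsilyl ether of aldehyde 19 | O=C1O[C@H](/C=C(\CC/C=C(/COCc2ccc(OC)cc2)[C@H](O[Si](CC)(CC)CC)C=O)CO[Si](c2ccccc2)(c2ccccc2)C(C)(C)C)C=C1CBr
F2 | step 12 | 8-epi macrocycle: 8α-hydroxy-9α-(triethylsilyloxy)-14-[(4-methoxyphenyl)methoxy]-15-{[tert-butyl(diphenyl)silyl]oxy}-cis,cis-germacra-1(10),4,11(13)-trien-6α,12-olide | C=C1C(=O)O[C@@H]2/C=C(/CO[Si](c3ccccc3)(c3ccccc3)C(C)(C)C)CC/C=C(/COCc3ccc(OC)cc3)[C@H](O[Si](CC)(CC)CC)[C@H](O)[C@@H]12
F3 | step 12 | 8β-angeloyloxy-9α-(triethylsilyloxy) macrocycle | C=C1C(=O)O[C@@H]2/C=C(/CO[Si](c3ccccc3)(c3ccccc3)C(C)(C)C)CC/C=C(/COCc3ccc(OC)cc3)[C@H](O[Si](CC)(CC)CC)[C@@H](OC(=O)/C(C)=C\C)[C@@H]12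
F4 | step 12 | 8β-angeloyloxy-9α-hydroxy macrocycle | C=C1C(=O)O[C@@H]2/C=C(/CO[Si](c3ccccc3)(c3ccccc3)C(C)(C)C)CC/C=C(/COCc3ccc(OC)cc3)[C@H](O)[C@@H](OC(=O)/C(C)=C\C)[C@@H]12
F5 | step 11 | 8,9-bis(trimethylsilyl) ether of diol 18 | O=C1O[C@H](/C=C(\CC/C=C(/COCc2ccc(OC)cc2)[C@H](O[Si](C)(C)C)CO[Si](C)(C)C)CO[Si](c2ccccc2)(c2ccccc2)C(C)(C)C)C=C1CBr
F6 | step 11 | 9-O-trimethylsilyl ether of aldehyde 19 | O=C1O[C@H](/C=C(\CC/C=C(/COCc2ccc(OC)cc2)[C@H](O[Si](C)(C)C)C=O)CO[Si](c2ccccc2)(c2ccccc2)C(C)(C)C)C=C1CBr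
F7 | step 13 | 8β,9α-bis{2-[bis(2-methylphenoxy)phosphoryl]propanoyloxy} macrocycle (phosphonate α-carbons as a mixture) | C=C1C(=O)O[C@@H]2/C=C(/CO[Si](c3ccccc3)(c3ccccc3)C(C)(C)C)CC/C=C(/COCc3ccc(OC)cc3)[C@H](OC(=O)C(C)P(=O)(Oc3ccccc3C)Oc3ccccc3C)[C@@H](OC(=O)C(C)P(=O)(Oc3ccccc3C)Oc3ccccc3C)[C@@H]12
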